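Whatever is charged as substrate stays in the flask as substrate, as target or as something unseen, and that unseen part, the gap, is what these runs let you read.

| flask | substrate | coupling partner | initiator | remark | time |
|---|---|---|---|---|---|
| spring | 0.020 M | 0.022 M (in portions, 4) | 1.3 mM | run made earlier; portions every 3.0 min |  |
| dusk | 0.020 M | 0.022 M (in portions, 4) | 2 mM | run made earlier; portions every 3.0 min |  |
| noon | 0.010 M | 0.022 M (in portions, 4) | 0.92 mM | run made earlier; portions every 3.0 min |  |
| Wednesday's | 0.020 M | 0.0220 M (in portions, 4) | 0.92 mM | the portions of coupling partner follow each other after 3.0 min, the first at the start | 20 min |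
| Thursday's | 0.020 M | 0.0220 M | 0.92 mM | everything together at the start | 20 min |

| run | time / min | target / % | substrate / % |
|---|---|---|---|
| spring | 3.00 | 6.9 | 91.0 |
| spring | 6.00 | 13.7 | 81.3 |
| spring | 10.0 | 23.7 | 70.0 |
| spring | 12.0 | 28.2 | 66.1 |
| dusk | 1.00 | 3.0 | 95.4 |
| dusk | 2.00 | 6.3 | 90.1 |
| dusk | 5.00 | 14.4 | 79.1 |
| dusk | 12.0 | 31.5 | 58.0 |
| noon | 1.00 | 3.5 | 95.0 |
| noon | 2.00 | 6.9 | 90.0 |
| noon | 5.00 | 16.6 | 78.9 |
| noon | 12.0 | 35.6 | 59.7 |

(standard deviation of a reading: 0.5 percentage points)

- a reading or a percentage of target counts all its forms, free or not

1. the flask that ends with the higher amount of target, in percent of the substrate charged, or "neither" when 2 percentage points or less lies between them (Wednesday's / Thursday's / neither)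
2. final target, as a percentage of the substrate charged, in Wednesday's
3. final target, as a percentage of the substrate charged, in Thursday's

Divide target gained by substrate spent and time drops out. In the spring run up to 6.00 min, with two portions of coupling partner in, this selectivity, target gained per substrate spent, reads 73.3%. From there to 12.0 min it reads 95.4%, higher than before, and the gap in the spring run reads 5 percentage points at 6.00 min and 5.7 points at 12.0 min.

Now build the flask up. Take the main step first, each spent substrate becoming a target, with the rate going as the square root of [initiator]: dusk spent 1.24 times what spring spent by 12.0 min, and the root gives 1.24. Spring's first stretch, scaled to 0.92 mM, is 15.7%, so 20 min at that pace spends 52.3% in either flask.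

Add the slowing: spring's second stretch spent 81.3% of its first, and repeating that ratio lowers the total to 41.9%, still a tie. Add the loss: Thursday's holds the whole partner charge from the start, so I give it 95.4% throughout, which makes 40.0%. Wednesday's follows spring's portions, so 73.3% on the first stretch and 95.4% afterwards make 36.5%. My reckoning puts Thursday's ahead by 3.5 points, beyond the margin of 2 points.

The forecast differs: neither, with 35% in Wednesday's and 35% in Thursday's, since “Partner seems to be about zero order”.

The flasks give Thursday's, with 33.5% in Wednesday's and 40.9% in Thursday's.

    initiator → 2 initiating radical (k = 0.120 /min)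
    substrate + initiating radical → capped initiator + first chain carrier (k = 8.10 × 10⁵ /M/s)
    coupling partner + first chain carrier → target + second chain carrier (k = 3.30 × 10⁵ /M/min)
    substrate + second chain carrier → by-product + first chain carrier (k = 12000 /M/s)
    2 first chain carrier → ended chains A (k = 2.00 × 10⁷ /M/s)
    2 second chain carrier → ended chains B (k = 4.00 × 10⁸ /M/s)
    target ⇌ isomer of the product (K = 0.720, k = 0.00890 /min)
    coupling partner + target ⇌ idle adduct, settled at all times (K = 1500 /M)

Wednesday's spent 38.5% of its substrate at a selectivity of 87.0%, above 73.3%, while Thursday's spent 43.7% at 93.5%, so Thursday's spent more and turned a larger part of it into target. Their gaps hold ended chains A, 4.79% in Wednesday's against 2.55% in Thursday's, and isomer of the product, 0.194% against 0.310%. The neighbouring flask, Wednesday's recipe with 0.0037 M of initiator, spent 71.3% and holds 48.5% of target, a selectivity of 68.1%, lower than 73.3%, and its ended chains A stand at 22.2%.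

The earlier runs and the new flask stem from a simulated flask on assumed constants, and the scatter is random.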